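**Retrosynthetic overview**

1. The five MOM ethers come off last. The (E)-styryl arm at C6 is disconnected by a Heck coupling of a C6 bromide with MOM-protected 4-vinylguaiacol.
2. Key disconnection: the O1–C2 bond of the dihydrofuran. C2 is benzylic to the guaiacyl ring and para to its oxygen, and O1 sits on ring A ortho to C3a. A C2 cation, released from a C2 carboxyl group (N-hydroxyphthalimide ester) by decarboxylative radical–polar crossover, is therefore closed by an ortho OMOM oxygen of ring A, which is symmetric about its C3a–C6 axis.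
3. The 2,3,3-triarylpropanoic acid with C3 set comes from a cis-3,4-diaryl dihydrocoumarin. This is made by an isothiourea-catalysed [4+2] of the ring A ortho-quinone methide with the ammonium enolate of MOM-protected homovanillic acid.
4. The quinone methide precursor (a 2-(sulfonylmethyl)phenol) comes from 4-bromo-2,6-dimethoxybenzaldehyde and the Grignard reagent of MOM-protected 5-bromoresorcinol.
5. Ring order: the benzene rings are bought; a temporary δ-lactone ring forms in step 7 and is opened in step 8; the dihydrofuran ring forms in step 10.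

Key step: step 10

Remark: the carbon that becomes C2 is carried as an epimer mixture from step 8 on, because it is planarised in step 10. The sense of induction in step 7 is set by the choice of catalyst enantiomer and is to be confirmed on lactone 14 (bromine allows anomalous-dispersion X-ray analysis).

**Route**

Step 1
Reactants: 1 5-bromoresorcinol
Product: 2 1-bromo-3,5-bis(methoxymethoxy)benzene
Conditions: MOMCl (2.5 equiv), i-Pr2NEt (3 equiv), CH2Cl2, 0 °C to rt
Reagents that add atoms: chloromethyl methyl ether (MOMCl), COCCl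
Why: Williamson-type O-alkylation of both phenols with the reactive α-chloro ether.

Step 2
Reactants: 3 4-bromo-2,6-dimethoxybenzaldehyde
Product: 4 4-bromo-2,6-dihydroxybenzaldehyde
Conditions: BBr3 (3 equiv), CH2Cl2, −78 °C to rt; H2O
Reagents that add atoms: none
Why: BBr3 ether cleavage (Lewis acid–base adduct, then bromide attack on the methyl group), helped by chelation to the ortho formyl group; the aryl bromide and the aldehyde should survive.

Step 3
Reactants: 4 4-bromo-2,6-dihydroxybenzaldehyde
Product: 5 4-bromo-2-hydroxy-6-(methoxymethoxy)benzaldehyde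
Conditions: MOMCl (1.05 equiv), i-Pr2NEt (1.2 equiv), CH2Cl2, 0 °C
Reagents that add atoms: chloromethyl methyl ether (MOMCl), COCCl
Why: Selective mono-O-alkylation: once one phenol is capped, the remaining OH is held in a hydrogen bond to the formyl oxygen and is much less nucleophilic, so one equivalent of MOMCl should stop at the mono-ether.

Step 4
Reactants: 2 1-bromo-3,5-bis(methoxymethoxy)benzene; 5 4-bromo-2-hydroxy-6-(methoxymethoxy)benzaldehyde
Product: 7 5-bromo-2-{[3,5-bis(methoxymethoxy)phenyl](hydroxy)methyl}-3-(methoxymethoxy)phenol (racemic), via arylmagnesium bromide 6 (not isolated)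
Conditions: 2 (2.3 equiv), Mg, THF, 45 °C; then 5 (1 equiv), THF, 0 °C to rt; pH 7 phosphate buffer
Reagents that add atoms: none
Why: Grignard formation and 1,2-addition to the aldehyde; the first equivalent only deprotonates the phenol, the aryl bromide of 5 is inert to the arylmagnesium reagent at 0 °C, and the new carbinol centre is racemic, which is immaterial because it is planarised in the quinone methide.

Step 5
Reactants: 7 5-bromo-2-{[3,5-bis(methoxymethoxy)phenyl](hydroxy)methyl}-3-(methoxymethoxy)phenol
Product: 8 5-bromo-2-{[3,5-bis(methoxymethoxy)phenyl](4-methylbenzenesulfonyl)methyl}-3-(methoxymethoxy)phenol (racemic)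
Conditions: p-TolSO2H (1.5 equiv, freshly prepared), CH2Cl2, rt
Reagents that add atoms: p-toluenesulfinic acid, Cc1ccc(cc1)S(=O)O
Why: Acid-promoted ionisation of the ortho-hydroxybenzhydrol to the ortho-quinone methide and 1,4-addition of sulfinate through sulfur is the standard preparation of 2-(sulfonylmethyl)phenols, and the weak sulfinic acid in an aprotic solvent should leave the aryl MOM ethers in place.

Step 6
Reactants: 9 homovanillic acid
Product: 11 [3-methoxy-4-(methoxymethoxy)phenyl]acetic acid, via methoxymethyl ester 10 (not isolated)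
Conditions: MOMCl (2.4 equiv), i-Pr2NEt (3 equiv), CH2Cl2, 0 °C to rt; then LiOH (3 equiv), THF/H2O, rt; 1 M HCl to pH 4, 0 °C
Reagents that add atoms: chloromethyl methyl ether (MOMCl), COCCl; lithium hydroxide, [Li+].[OH-]
Why: The phenol and the carboxyl group are both alkylated and the acetal ester is then saponified selectively, the aryl MOM ether being stable to base and to brief mild acid.

Step 7
Reactants: 11 [3-methoxy-4-(methoxymethoxy)phenyl]acetic acid; 8 5-bromo-2-{[3,5-bis(methoxymethoxy)phenyl](4-methylbenzenesulfonyl)methyl}-3-(methoxymethoxy)phenol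
Product: 14 (3S,4R)-7-bromo-4-[3,5-bis(methoxymethoxy)phenyl]-3-[3-methoxy-4-(methoxymethoxy)phenyl]-5-(methoxymethoxy)chroman-2-one (3,4-cis), via mixed pivalic anhydride 12 (not isolated), via ortho-quinone methide 13 (not isolated)
Conditions: 11 (1.5 equiv), t-BuCOCl (1.5 equiv), i-Pr2NEt (1.5 equiv), CH2Cl2, 0 °C; then 8 (1 equiv), HyperBTM [cis-3-isopropyl-2-phenyl-3,4-dihydro-2H-benzo[4,5]thiazolo[3,2-a]pyrimidine] (10 mol%, whichever enantiomer leads to the 3S,4R lactone), Cs2CO3 (2.5 equiv), CH2Cl2, 0 °C to rt
Reagents that add atoms: none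
Why: Isothiourea-catalysed Michael addition–lactonisation (formal [4+2]) of a C1-ammonium enolate with an ortho-quinone methide released in situ from a 2-(sulfonylmethyl)phenol is a known route to 3,4-diaryl dihydrocoumarins; the catalyst holds the (Z)-enolate by its 1,5-O···S contact and shields one face with its phenyl group, the cis-selective endo approach of the heterodiene then sets C4 as R, and because only C4 survives to the target the lactone is taken on as a single diastereomer.

Step 8
Reactants: 14 (3S,4R)-7-bromo-4-[3,5-bis(methoxymethoxy)phenyl]-3-[3-methoxy-4-(methoxymethoxy)phenyl]-5-(methoxymethoxy)chroman-2-one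
Product: 17 (3R)-3-[4-bromo-2,6-bis(methoxymethoxy)phenyl]-3-[3,5-bis(methoxymethoxy)phenyl]-2-[3-methoxy-4-(methoxymethoxy)phenyl]propanoic acid (C2 epimer mixture), via dilithium phenoxide carboxylate 15 (not isolated), via methoxymethyl ester 16 (not isolated)
Conditions: LiOH·H2O (2.2 equiv), THF/H2O, rt; evaporate, dry (toluene azeotrope); MOMCl (3 equiv), DMF, 0 °C; then LiOH (3 equiv), THF/MeOH/H2O, rt; 1 M HCl to pH 4–5, 0 °C
Reagents that add atoms: chloromethyl methyl ether (MOMCl), COCCl; lithium hydroxide, [Li+].[OH-]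
Why: Saponification of the aryl ester (lactone), double O-alkylation of the phenoxide–carboxylate and hydrolysis of the labile MOM ester give the acid with the ring A oxygen capped so that it cannot re-lactonise; C3 is not acidic under these conditions and stays R, while C2 may epimerise without consequence.

Step 9
Reactants: 17 (3R)-3-[4-bromo-2,6-bis(methoxymethoxy)phenyl]-3-[3,5-bis(methoxymethoxy)phenyl]-2-[3-methoxy-4-(methoxymethoxy)phenyl]propanoic acid
Product: 18 1,3-dioxoisoindolin-2-yl (3R)-3-[4-bromo-2,6-bis(methoxymethoxy)phenyl]-3-[3,5-bis(methoxymethoxy)phenyl]-2-[3-methoxy-4-(methoxymethoxy)phenyl]propanoate (C2 epimer mixture)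
Conditions: N-hydroxyphthalimide (1.1 equiv), DIC (1.2 equiv), DMAP (10 mol%), CH2Cl2, rt
Reagents that add atoms: N-hydroxyphthalimide, O=C1c2ccccc2C(=O)N1O
Why: Steglich-type carbodiimide esterification gives the redox-active ester; no free phenol is left that could re-close the lactone, and the epimerisable C2 is irrelevant.

Step 10
Reactants: 18 1,3-dioxoisoindolin-2-yl (3R)-3-[4-bromo-2,6-bis(methoxymethoxy)phenyl]-3-[3,5-bis(methoxymethoxy)phenyl]-2-[3-methoxy-4-(methoxymethoxy)phenyl]propanoate
Product: 19 (2R,3R)-6-bromo-3-[3,5-bis(methoxymethoxy)phenyl]-2-[3-methoxy-4-(methoxymethoxy)phenyl]-4-(methoxymethoxy)-2,3-dihydro-1-benzofuran (2,3-trans)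
Conditions: 12-phenyl-12H-benzo[b]phenothiazine (10 mol%), LiBF4 (20 mol%), dry MeCN, blue LEDs (about 440 nm), rt, argon
Reagents that add atoms: none
Why: Proposed new method: the excited phenothiazine transfers an electron to the phthalimide ester, which fragments to phthalimide anion, CO2 and the C2 benzylic radical, and the phenothiazine radical cation then oxidises this electron-rich radical (radical–polar crossover) to the C2 cation, a para-alkoxybenzylic cation stabilised by the guaiacyl oxygen. The closest known reaction is the photoredox decarboxylative etherification of N-(acyloxy)phthalimides with alcohols, the redox-neutral counterpart of Hofer–Moest oxidation; what is new is that the nucleophile is an aryl methoxymethyl ether oxygen (a participation known from halo-etherification), whose oxonium ion then passes its methoxymethyl group to phthalimide anion. The dihydrofuran ring closes by 5-exo-trig attack of a ring A ortho oxygen on the planar cation, and because the two ortho OMOM groups are equivalent only one constitution can form. C2 is created from a planar cation and the guaiacyl group should take the face anti to the C3 resorcinyl group, giving the trans (2R,3R) ring, which is also the more stable isomer, while C3 is not involved and keeps the configuration set in step 7. The step needs ring closure to outrun loss of the C3 proton and capture by phthalimide anion, which the five-atom proximity of the ether oxygen and the absence of added base or external nucleophile should secure; the ester is also reduced far more easily than the electron-rich C6–Br bond.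

Step 11
Reactants: 20 4-vinylguaiacol (2-methoxy-4-vinylphenol)
Product: 21 4-ethenyl-2-methoxy-1-(methoxymethoxy)benzene
Conditions: MOMCl (1.3 equiv), i-Pr2NEt (1.5 equiv), CH2Cl2, 0 °C to rt (trace BHT)
Reagents that add atoms: chloromethyl methyl ether (MOMCl), COCCl
Why: Williamson-type MOM protection, which keeps the vinylphenol from polymerising and from binding palladium in the Heck step.

Step 12
Reactants: 19 (2R,3R)-6-bromo-3-[3,5-bis(methoxymethoxy)phenyl]-2-[3-methoxy-4-(methoxymethoxy)phenyl]-4-(methoxymethoxy)-2,3-dihydro-1-benzofuran; 21 4-ethenyl-2-methoxy-1-(methoxymethoxy)benzene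
Product: 22 (2R,3R)-3-[3,5-bis(methoxymethoxy)phenyl]-2-[3-methoxy-4-(methoxymethoxy)phenyl]-4-(methoxymethoxy)-6-{(E)-2-[3-methoxy-4-(methoxymethoxy)phenyl]ethenyl}-2,3-dihydro-1-benzofuran
Conditions: 21 (1.5 equiv), Pd(P(t-Bu)3)2 (5 mol%), Cy2NMe (1.5 equiv), 1,4-dioxane, 80 °C
Reagents that add atoms: none
Why: Mizoroki–Heck reaction: oxidative addition of the C6–Br bond to zerovalent palladium, syn insertion of the styrene at its terminal carbon and syn β-hydride elimination should give the (E)-stilbene, with the benzylic ether and both stereocentres untouched.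

Step 13
Reactants: 22 (2R,3R)-3-[3,5-bis(methoxymethoxy)phenyl]-2-[3-methoxy-4-(methoxymethoxy)phenyl]-4-(methoxymethoxy)-6-{(E)-2-[3-methoxy-4-(methoxymethoxy)phenyl]ethenyl}-2,3-dihydro-1-benzofuran
Product: 23 (2R,3R)-3-(3,5-dihydroxyphenyl)-2-(4-hydroxy-3-methoxyphenyl)-6-[(E)-2-(4-hydroxy-3-methoxyphenyl)ethenyl]-2,3-dihydro-1-benzofuran-4-ol (target)
Conditions: HCl (1.25 M in MeOH), THF, 40 °C
Reagents that add atoms: none
Why: Acid-catalysed acetal exchange with methanol should remove all five MOM ethers while the methyl ethers stay, and any reversible ionisation of the O1–C2 bond under acid can only return the more stable trans ring because C3 is not affected.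

**Compound list**

1 | 5-bromoresorcinol (5-bromobenzene-1,3-diol) | Oc1cc(O)cc(Br)c1 | starting material
2 | 1-bromo-3,5-bis(methoxymethoxy)benzene | COCOc1cc(Br)cc(OCOC)c1 | intermediate
3 | 4-bromo-2,6-dimethoxybenzaldehyde | COc1cc(Br)cc(OC)c1C=O | starting material
4 | 4-bromo-2,6-dihydroxybenzaldehyde | O=Cc1c(O)cc(Br)cc1O | intermediate
5 | 4-bromo-2-hydroxy-6-(methoxymethoxy)benzaldehyde | COCOc1cc(Br)cc(O)c1C=O | intermediate
6 | 3,5-bis(methoxymethoxy)phenylmagnesium bromide | COCOc1cc([Mg]Br)cc(OCOC)c1 | intermediate (not isolated)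
7 | 5-bromo-2-{[3,5-bis(methoxymethoxy)phenyl](hydroxy)methyl}-3-(methoxymethoxy)phenol, racemic | COCOc1cc(Br)cc(O)c1C(O)c1cc(OCOC)cc(OCOC)c1 | intermediate
8 | 5-bromo-2-{[3,5-bis(methoxymethoxy)phenyl](4-methylbenzenesulfonyl)methyl}-3-(methoxymethoxy)phenol, racemic | COCOc1cc(Br)cc(O)c1C(c1cc(OCOC)cc(OCOC)c1)S(=O)(=O)c1ccc(C)cc1 | intermediate
9 | homovanillic acid | COc1cc(CC(=O)O)ccc1O | starting material
10 | methoxymethyl [3-methoxy-4-(methoxymethoxy)phenyl]acetate | COCOC(=O)Cc1ccc(OCOC)c(OC)c1 | intermediate (not isolated)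
11 | [3-methoxy-4-(methoxymethoxy)phenyl]acetic acid | COCOc1ccc(CC(=O)O)cc1OC | intermediate
12 | [3-methoxy-4-(methoxymethoxy)phenyl]acetic pivalic anhydride | COCOc1ccc(CC(=O)OC(=O)C(C)(C)C)cc1OC | intermediate (not isolated)
13 | 6-{[3,5-bis(methoxymethoxy)phenyl]methylidene}-3-bromo-5-(methoxymethoxy)cyclohexa-2,4-dien-1-one (ortho-quinone methide, alkene geometry not defined) | COCOC1=CC(Br)=CC(=O)C1=Cc1cc(OCOC)cc(OCOC)c1 | intermediate (not isolated)
14 | (3S,4R)-7-bromo-4-[3,5-bis(methoxymethoxy)phenyl]-3-[3-methoxy-4-(methoxymethoxy)phenyl]-5-(methoxymethoxy)chroman-2-one (3,4-cis) | O=C1Oc2cc(Br)cc(OCOC)c2[C@@H](c2cc(OCOC)cc(OCOC)c2)[C@H]1c1ccc(OCOC)c(OC)c1 | intermediate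
15 | dilithium (3R)-3-[4-bromo-2-oxido-6-(methoxymethoxy)phenyl]-3-[3,5-bis(methoxymethoxy)phenyl]-2-[3-methoxy-4-(methoxymethoxy)phenyl]propanoate (C2 not defined) | [Li+].[Li+].[O-]C(=O)C(c1ccc(OCOC)c(OC)c1)[C@H](c1cc(OCOC)cc(OCOC)c1)c1c([O-])cc(Br)cc1OCOC | intermediate (not isolated)
16 | methoxymethyl (3R)-3-[4-bromo-2,6-bis(methoxymethoxy)phenyl]-3-[3,5-bis(methoxymethoxy)phenyl]-2-[3-methoxy-4-(methoxymethoxy)phenyl]propanoate (C2 epimer mixture) | COCOC(=O)C(c1ccc(OCOC)c(OC)c1)[C@H](c1cc(OCOC)cc(OCOC)c1)c1c(OCOC)cc(Br)cc1OCOC | intermediate (not isolated)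
17 | (3R)-3-[4-bromo-2,6-bis(methoxymethoxy)phenyl]-3-[3,5-bis(methoxymethoxy)phenyl]-2-[3-methoxy-4-(methoxymethoxy)phenyl]propanoic acid (C2 epimer mixture) | OC(=O)C(c1ccc(OCOC)c(OC)c1)[C@H](c1cc(OCOC)cc(OCOC)c1)c1c(OCOC)cc(Br)cc1OCOC | intermediate
18 | 1,3-dioxoisoindolin-2-yl ester of acid 17 (C2 epimer mixture; key-step precursor) | O=C(ON1C(=O)c2ccccc2C1=O)C(c1ccc(OCOC)c(OC)c1)[C@H](c1cc(OCOC)cc(OCOC)c1)c1c(OCOC)cc(Br)cc1OCOC | intermediate
19 | (2R,3R)-6-bromo-3-[3,5-bis(methoxymethoxy)phenyl]-2-[3-methoxy-4-(methoxymethoxy)phenyl]-4-(methoxymethoxy)-2,3-dihydro-1-benzofuran (trans; key-step product) | Brc1cc(OCOC)c2c(c1)O[C@@H](c1ccc(OCOC)c(OC)c1)[C@@H]2c1cc(OCOC)cc(OCOC)c1 | intermediate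
20 | 4-vinylguaiacol (2-methoxy-4-vinylphenol) | C=Cc1ccc(O)c(OC)c1 | starting material
21 | 4-ethenyl-2-methoxy-1-(methoxymethoxy)benzene | C=Cc1ccc(OCOC)c(OC)c1 | intermediate
22 | (2R,3R)-3-[3,5-bis(methoxymethoxy)phenyl]-2-[3-methoxy-4-(methoxymethoxy)phenyl]-4-(methoxymethoxy)-6-{(E)-2-[3-methoxy-4-(methoxymethoxy)phenyl]ethenyl}-2,3-dihydro-1-benzofuran | COCOc1ccc(/C=C/c2cc(OCOC)c3c(c2)O[C@@H](c2ccc(OCOC)c(OC)c2)[C@@H]3c2cc(OCOC)cc(OCOC)c2)cc1OC | intermediate
23 | (2R,3R)-3-(3,5-dihydroxyphenyl)-2-(4-hydroxy-3-methoxyphenyl)-6-[(E)-2-(4-hydroxy-3-methoxyphenyl)ethenyl]-2,3-dihydro-1-benzofuran-4-ol | COc1cc(/C=C/c2cc(O)c3c(c2)O[C@@H](c2ccc(O)c(OC)c2)[C@@H]3c2cc(O)cc(O)c2)ccc1O | target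

**Step count and risks**

Total step count: 13.
Longest linear sequence: 10 steps (3 → 4 → 5 → 7 → 8 → 14 → 17 → 18 → 19 → 22 → 23; steps 2, 3, 4, 5, 7, 8, 9, 10, 12, 13).

Steps most likely to fail:

1. Step 10 (proposed new method). The C2 cation may lose the C3 proton faster than the weakly nucleophilic aryl ether oxygen closes, which would erase C3. Phthalimide anion may trap the cation before ring closure. The excited catalyst may also reduce the C6–Br bond. Fallback with known chemistry, setting out from 18: the same photocatalysis is run with methanol (10 equiv) as external nucleophile, the established intermolecular decarboxylative etherification, and should give the benzylic methyl ether F1 (C2 epimers, diaryl carbon unchanged). Treatment of F1 with HCl in MeOH removes the five MOM groups and ionises the para-hydroxybenzylic ether. A free ring A phenol then closes the dihydrofuran in a classical acid-mediated cyclisation under thermodynamic (trans) control to give the tetraphenol bromide F2. Re-protection of its four phenols with MOMCl and i-Pr2NEt in DMF comes back to the route at 19.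

2. Step 7. Facial discrimination at the methide carbon may be poor, because it is flanked by an OMOM group and an aryl ring. Cis and trans adducts from the same enolate face would carry opposite C4 configuration and erode the enantiomeric purity. O-acylation of phenol 8 by the acyl donor may also compete with quinone methide release. Fallback, setting out from 8 and 11: the annulation is run with the achiral isothiourea DHPB (3,4-dihydro-2H-pyrimido[2,1-b][1,3]benzothiazole) under otherwise the same conditions to give the racemic cis-lactone F3. This is resolved by preparative supercritical-fluid chromatography on an amylose tris(3,5-dimethylphenylcarbamate) phase; the (3S,4R) enantiomer is 14, where the route is rejoined.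

3. Step 8. The δ-lactone may re-close, by phenoxide attack on the carboxyl group once it is alkylated or on acidification, in competition with O-alkylation of the hindered phenoxide. Fallback, setting out from 14: LiBH4 in THF reduces the lactone to the phenol primary alcohol F4, which cannot re-lactonise. K2CO3 and MOMCl in acetone alkylate only the phenol to give the MOM-protected primary alcohol F5. Oxidation in two stages (Dess–Martin periodinane, then NaClO2, NaH2PO4 and 2-methyl-2-butene in t-BuOH/H2O) returns to the route at acid 17.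

**Further compounds**

F1 | step 10 | 5-bromo-2-{(1R)-1-[3,5-bis(methoxymethoxy)phenyl]-2-methoxy-2-[3-methoxy-4-(methoxymethoxy)phenyl]ethyl}-1,3-bis(methoxymethoxy)benzene (benzylic methyl ether, epimers at the methoxy-bearing carbon, diaryl carbon as in 18) | COC(c1ccc(OCOC)c(OC)c1)[C@H](c1cc(OCOC)cc(OCOC)c1)c1c(OCOC)cc(Br)cc1OCOC
F2 | step 10 | (2R,3R)-6-bromo-3-(3,5-dihydroxyphenyl)-2-(4-hydroxy-3-methoxyphenyl)-2,3-dihydro-1-benzofuran-4-ol | Brc1cc(O)c2c(c1)O[C@@H](c1ccc(O)c(OC)c1)[C@@H]2c1cc(O)cc(O)c1
F3 | step 7 | rac-(3S*,4R*)-7-bromo-4-[3,5-bis(methoxymethoxy)phenyl]-3-[3-methoxy-4-(methoxymethoxy)phenyl]-5-(methoxymethoxy)chroman-2-one (racemic cis-lactone) | O=C1Oc2cc(Br)cc(OCOC)c2C(c2cc(OCOC)cc(OCOC)c2)C1c1ccc(OCOC)c(OC)c1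
F4 | step 8 | (3R)-3-[4-bromo-2-hydroxy-6-(methoxymethoxy)phenyl]-3-[3,5-bis(methoxymethoxy)phenyl]-2-[3-methoxy-4-(methoxymethoxy)phenyl]propan-1-ol (C2 not specified) | OCC(c1ccc(OCOC)c(OC)c1)[C@H](c1cc(OCOC)cc(OCOC)c1)c1c(O)cc(Br)cc1OCOC
F5 | step 8 | (3R)-3-[4-bromo-2,6-bis(methoxymethoxy)phenyl]-3-[3,5-bis(methoxymethoxy)phenyl]-2-[3-methoxy-4-(methoxymethoxy)phenyl]propan-1-ol (C2 not specified) | OCC(c1ccc(OCOC)c(OC)c1)[C@H](c1cc(OCOC)cc(OCOC)c1)c1c(OCOC)cc(Br)cc1OCOC
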